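## Structural features

The centre of the molecule is a tetrahydrofuran ring (O1, C2 to C5) that carries a 3-methoxy-4-oxyphenyl (guaiacyl) ring on C2 (ring A) and on C5 (ring B) and a methyl group on C3 and on C4. Its four contiguous stereocentres are 2S,3S,4S,5R: the aryl groups are cis across the ring oxygen, C2/C3 and C3/C4 are trans, and C4/C5 are cis, so the ring has no symmetry. The phenolic oxygen of each guaiacyl ring is etherified by a 1-(3,4-dimethoxyphenyl)-1-hydroxypropan-2-yl chain. Both carbinol carbons (C7 on the ring A chain, C7' on the ring B chain) are R, but the ether carbons differ: C8 is S (erythro chain) and C8' is R (threo chain). The two phenols therefore have to be told apart, the two chains need enantiomeric three-carbon units, and the two carbinols need opposite modes of carbonyl reduction. Both ring C–O bonds are benzylic ethers of para-oxygenated aryl groups and ionise under acid. The chain carbinols are electron-rich benzylic alcohols, and the α-aryloxy ketones that precede them can epimerise at C8 under base. The real difficulty is C5: its aryl group is cis to the C4 methyl, the less stable arrangement, next to a C2 centre in the more stable trans arrangement, so C5 must be set kinetically and then kept away from acid. The key step uses exactly this feature. The O1–C5 bond with the aryl cis to the C4 methyl is what an invertive opening of a trans-2-aryl-3-methylcyclopropane-1,1-diester at its benzylic carbon produces, and the closure of C2–C3 puts the two aryl groups 2,5-cis.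

## Logic of the disconnections

30 to 29: the C7–H bond of the ring A chain is cut, which turns the carbinol into a ketone. C7 sits next to C8 and can be set from it through a chelate, so only an sp2 carbon has to be carried. The forward reduction must deliver hydride anti (erythro) and tolerate the free C7' alcohol.

29 to 24 and 28: the C8–O aryl ether bond is cut. This removes a ten-carbon unit and one stereocentre in a convergent step. The forward step must be an SN2 displacement with clean inversion and no enolisation, and the phenol must react in preference to the secondary alcohol.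

24 to 23, 22, then 16 and 21: the benzyl C–O bond, the C7'–H bond and the C8'–O bond of the ring B chain are cut in turn. The logic is that of the ring A chain in the mirror-image series of the three-carbon unit, but the reduction must now go through the non-chelated transition state (threo). The hydrogenolysis must spare the secondary benzylic C–O bonds.

16 to 15: the allyl C–O bond is cut. Allyl on ring B and benzyl on ring A distinguish the two phenols, and the allyl group must come off under neutral conditions.

15 to 14, 13 and 12: the C3 methyl is traced back through sulfonate and carbinol to an ester. An ester at C3 is what the annulation leaves and it makes C3 epimerisable. The forward hydride steps must leave all ethers alone.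

12 to 10 (through 11): a second ester is put back on C3. This removes the C3 stereocentre and returns the malonate carbon. Forward, loss of one ester must be followed by equilibration to the trans,trans isomer.

10 to 8 and 9: O1–C5 and C2–C3 are cut. This is the strategic cut: it opens the only ring of the core, removes two stereocentres and divides the core into two pieces of similar size. Forward, the opening at C5 must be invertive and the closure must give the 2,5-cis ring.

8 to 7, 6 and 5: the cyclopropane methyl is traced to a formyl group, because formyl is what the catalytic cyclopropanation needs. The forward deoxygenation must be a two-electron process, since a radical or cation at this carbon would open the three-membered ring.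

5 to 3 and 4: both bonds from the malonate carbon to the former alkene carbons are cut. Two stereocentres then come from achiral materials under catalyst control. The forward step needs face selectivity at the β carbon and a trans closure.

3 to 1 and 2: the allyl C–O bond is cut, leaving two purchasable compounds.

21 to 20, then 18 and 19, then 17; likewise 28 to 27, then 26 and 19, then 25: the sulfonate S–O bond, the aryl–carbonyl bond and the amide C–N bond are cut. The stereocentre comes from the chiral pool and the aryl group from a purchasable Grignard reagent. Forward, the aryl group must add only once and the stereocentre must not enolise.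

## Other disconnections considered

Alternative 1: The cut is at both carbinol C–O bonds, made last by C–H hydroxylation; no ring is formed. In the forward direction the bisphenol A2 (the 7,7'-dideoxy compound with 4-hydroxy-3-methoxyphenyl end groups) would be oxidised by a flavin-dependent 4-alkylphenol oxidase of the vanillyl alcohol oxidase family with O2. Each end group would become an enzyme-bound p-quinone methide, to which water adds at C7 from one face to give A1; methylation of the two phenols would then lead to 30.
- In its favour: one catalyst would set both carbinols R whatever the configuration at C8, which is the pattern of 30. No single achiral hydride can do this, so on this point the alternative is better than the chosen plan, which needs two reduction regimes. It also avoids epimerisable α-aryloxy ketones and metal hydrides.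
- Against it here: enzymes of this class take small 4-alkylphenols through a narrow channel. A substrate with a bulky aryloxy group on the β carbon and a tetra-aryl body may not bind productively, and would have to do so twice. The quinone methide could also tautomerise to an enol ether instead of being hydrated.
- Comparison: on structure it touches only C7 and C7', whereas the chosen key step makes the ring and two ring stereocentres. On mechanism it is face-selective hydration of a planar quinone methide in a chiral pocket, against hydride delivery to a chelated or non-chelated ketone. On step economy it replaces two reductions by one oxidation and one methylation and needs protected vanillyl end groups, so it is about equal, not shorter.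

Alternative 2: The cut is the O1–C2 bond. In the forward direction the acyclic carbinol A4, with a free phenol on the benzyl end and a silyl ether on the carbinol aryl, would be oxidised at a carbon anode by two electrons to a p-quinone methide at C2. The C5 hydroxyl would attack it in a 5-exo-trig closure to give A3, the C2 aryl settling trans to the C3 methyl.
- In its favour: the C5–O bond is never broken, so the less stable cis centre is not at risk during ring formation. Here the alternative is equal to or better than the chosen plan, whose inversion takes place at an ionisable carbon. C2 forms in its preferred configuration, no chemical oxidant is needed, and A3 arrives with the two phenols already differentiated.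
- Against it here: A4 needs three contiguous stereocentres built by linear aldol and alkylation chemistry. A3 is oxidised at about the potential of A4 and still has a benzylic C2–H para to a free phenol, so over-oxidation and reopening are to be expected. The quinone methide can also be trapped by solvent or lose a proton to a styrene.
- Comparison: on structure it makes one bond and one stereocentre, against two bonds, one ring and two stereocentres in the chosen step. On mechanism it is oxidative generation of an electrophile captured by an internal alcohol, against SN2-like opening and aldol-type closure. On step economy the ring-forming step is equal, but the route to A4 should be longer than the five steps to 8.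

Alternative 3: The cut is at the two methyl–ring bonds, made on a lactone. In the forward direction Me2CuLi would add to the butenolide A6 anti to the aryl group and the enolate would be methylated with CH3I anti to the new methyl, giving the all-trans lactone A5. A ring B aryl nucleophile would later add to the lactone carbonyl, and reduction of the lactol through its oxocarbenium ion would have to place the new aryl cis to the adjacent methyl.
- In its favour: both methyl groups enter directly as methyl groups in one flask with dependable 1,2-induction. No ester has to be reduced to methyl, so for C3 and C4 the alternative is better in step economy than steps 7 to 10 of the chosen plan.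
- Against it here: the γ hydrogen of A6 is benzylic and vinylogously acidic, so cuprate or enolate base can erode the single enantiomer, and A6 itself needs an enantioselective synthesis. Ring B and C5 would come late, under Lewis acid, where the ring A benzylic ether can ionise and the wanted cis isomer is the less stable one.
- Comparison: on structure it sets C3 and C4 on an existing ring, whereas the chosen step makes the ring and sets C2 and C5. On mechanism it is substrate-controlled conjugate addition and alkylation, against a stereospecific annulation. On step economy it is shorter for the methyls and longer for the aryl groups, so about equal overall. The chosen plan is stronger on the security of absolute configuration, because C4 is fixed by a catalyst and cannot epimerise.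

Key step: step 6

Remark: C7/C8 denote the carbinol and ether carbons of the chain on ring A (the guaiacyl ring on C2), C7'/C8' those of the chain on ring B (on C5). The descriptor of C2 changes from R in diester 10 to S from 11 onwards through substituent priority only, not geometry. Coniferaldehyde 1 is assumed to be purchasable.

## Route

Step 1
Reactants: 1 coniferaldehyde; 2 allyl bromide
Product: 3 (E)-3-(4-allyloxy-3-methoxyphenyl)prop-2-enal
Conditions: K2CO3, DMF, rt
Reagents that add atoms: none
Why: Williamson O-alkylation of the phenoxide with an allylic bromide; carbonate is too weak a base to affect the enal.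

Step 2
Reactants: 3 (E)-3-(4-allyloxy-3-methoxyphenyl)prop-2-enal; 4 dimethyl bromomalonate
Product: 5 dimethyl (2S,3R)-2-(4-allyloxy-3-methoxyphenyl)-3-formylcyclopropane-1,1-dicarboxylate (aryl and formyl trans)
Conditions: (S)-α,α-diphenylprolinol trimethylsilyl ether (20 mol %), 2,6-lutidine, CH2Cl2, 0 °C → rt
Reagents that add atoms: none
Why: Aminocatalytic Michael-initiated ring closure: the bromomalonate anion should add to the β carbon of the E-iminium ion on the face away from the diphenyl(silyloxy)methyl group, and the resulting enamine should displace bromide in a 3-exo-tet closure that puts formyl trans to aryl. The (S)-catalyst should give the (2S,3R) ring, and the hindered base 2,6-lutidine is chosen to avoid base-induced reopening.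

Step 3
Reactants: 5 dimethyl (2S,3R)-2-(4-allyloxy-3-methoxyphenyl)-3-formylcyclopropane-1,1-dicarboxylate
Product: 6 dimethyl (2S,3R)-2-(4-allyloxy-3-methoxyphenyl)-3-(hydroxymethyl)cyclopropane-1,1-dicarboxylate
Conditions: NaBH4, MeOH/CH2Cl2, −20 °C; AcOH quench
Reagents that add atoms: none
Why: Chemoselective borohydride reduction of the aldehyde beside the malonate esters; the cold, buffered quench and immediate use should keep the new carbinol from lactonising onto the cis ester.

Step 4
Reactants: 6 dimethyl (2S,3R)-2-(4-allyloxy-3-methoxyphenyl)-3-(hydroxymethyl)cyclopropane-1,1-dicarboxylate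
Product: 7 dimethyl (2S,3R)-2-(4-allyloxy-3-methoxyphenyl)-3-(iodomethyl)cyclopropane-1,1-dicarboxylate
Conditions: PPh3, I2, imidazole, CH2Cl2, 0 °C
Reagents that add atoms: iodine, II
Why: Appel-type iodination: iodide displaces the alkoxyphosphonium group by SN2 at the primary carbon under neutral conditions, so no cyclopropylcarbinyl cation should form.

Step 5
Reactants: 7 dimethyl (2S,3R)-2-(4-allyloxy-3-methoxyphenyl)-3-(iodomethyl)cyclopropane-1,1-dicarboxylate
Product: 8 dimethyl (2S,3R)-2-(4-allyloxy-3-methoxyphenyl)-3-methylcyclopropane-1,1-dicarboxylate (aryl and methyl trans)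
Conditions: NaBH4, DMSO, 20 °C
Reagents that add atoms: none
Why: Polar SN2 hydride displacement of a primary iodide by borohydride in a dipolar aprotic solvent. A two-electron path is chosen because a radical or cation at this carbon would open the ring; the esters should be inert to NaBH4 in DMSO at this temperature and neither ring stereocentre is touched.

Step 6
Reactants: 8 dimethyl (2S,3R)-2-(4-allyloxy-3-methoxyphenyl)-3-methylcyclopropane-1,1-dicarboxylate; 9 4-benzyloxy-3-methoxybenzaldehyde
Product: 10 dimethyl (2R,4S,5R)-5-(4-allyloxy-3-methoxyphenyl)-2-(4-benzyloxy-3-methoxyphenyl)-4-methyltetrahydrofuran-3,3-dicarboxylate (aryls 2,5-cis, C5 aryl cis to C4 methyl)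
Conditions: Sn(OTf)2 (10 mol %), 9 (3 equiv), CH2Cl2, −20 → 0 °C
Reagents that add atoms: none
Why: Sn(OTf)2 (divalent tin) should bind the two ester carbonyls of 8 as a chelate and polarise the bond between the malonate carbon and the benzylic carbon; the carbonyl oxygen of 9 then attacks the benzylic carbon from the side opposite the departing malonate carbon within a tight ion pair, forming O1–C5 with inversion. The tin malonate/oxocarbenium zwitterion closes by attack of the malonate carbon on the oxocarbenium carbon, forming C2–C3. The closest known reaction type is the Lewis-acid-catalysed formal [3+2] annulation of 2-arylcyclopropane-1,1-diesters with aldehydes to 2,5-cis tetrahydrofurans. The single ring is closed in the second event, a 5-(enolexo)-endo-trig aldol-type addition, a mode that is accessible in practice when the acceptor is an oxocarbenium ion. C5 is controlled by the inversion, which turns the trans aryl/methyl pair of 8 into the cis C5-aryl/C4-methyl pair; C4 passes through unchanged and anchors the absolute configuration, so ionisation could cost diastereomeric purity at C5 but cannot racemise the product. C2 is controlled by the envelope transition state, in which the E-oxocarbenium ion keeps its aryl group pseudoequatorial and therefore cis to the C5 aryl. The step needs capture of the ion pair to be faster than full ionisation, than proton loss from C4 to an open styrylmalonate and than reopening of the product to the 2,5-trans isomer. The electron-rich, nucleophilic aldehyde in excess, the low temperature, the catalytic amount of promoter and a prompt basic quench should secure this; the allyl and benzyl ethers are spectators.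

Step 7
Reactants: 10 dimethyl (2R,4S,5R)-5-(4-allyloxy-3-methoxyphenyl)-2-(4-benzyloxy-3-methoxyphenyl)-4-methyltetrahydrofuran-3,3-dicarboxylate
Product: 12 methyl (2S,3S,4S,5R)-5-(4-allyloxy-3-methoxyphenyl)-2-(4-benzyloxy-3-methoxyphenyl)-4-methyltetrahydrofuran-3-carboxylate (ester trans to the C2 aryl and to the C4 methyl), via C3-epimeric monoester mixture 11 (not isolated)
Conditions: LiCl, H2O, DMSO, 135 °C; then NaOMe (cat.), MeOH, rt
Reagents that add atoms: none
Why: Krapcho dealkoxycarbonylation (chloride SN2 at the ester methyl, loss of CO2, protonation) followed by methoxide equilibration through the ester enolate. C3 is the only epimerisable centre and should settle trans to both neighbours; ring opening by β-elimination would be the reverse of a 5-endo-trig closure and should be slow.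

Step 8
Reactants: 12 methyl (2S,3S,4S,5R)-5-(4-allyloxy-3-methoxyphenyl)-2-(4-benzyloxy-3-methoxyphenyl)-4-methyltetrahydrofuran-3-carboxylate
Product: 13 [(2S,3R,4S,5R)-5-(4-allyloxy-3-methoxyphenyl)-2-(4-benzyloxy-3-methoxyphenyl)-4-methyltetrahydrofuran-3-yl]methanol
Conditions: LiAlH4, THF, 0 °C
Reagents that add atoms: none
Why: Hydride reduction of the ester to the primary alcohol; aryl allyl ether, aryl benzyl ether and ring ether are inert and no stereocentre is involved.

Step 9
Reactants: 13 [(2S,3R,4S,5R)-5-(4-allyloxy-3-methoxyphenyl)-2-(4-benzyloxy-3-methoxyphenyl)-4-methyltetrahydrofuran-3-yl]methanol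
Product: 14 [(2S,3R,4S,5R)-5-(4-allyloxy-3-methoxyphenyl)-2-(4-benzyloxy-3-methoxyphenyl)-4-methyltetrahydrofuran-3-yl]methyl methanesulfonate
Conditions: MsCl, Et3N, CH2Cl2, 0 °C
Reagents that add atoms: methanesulfonyl chloride, CS(=O)(=O)Cl
Why: O-sulfonylation of a primary alcohol under basic conditions that do not threaten the acid-sensitive benzylic ethers.

Step 10
Reactants: 14 [(2S,3R,4S,5R)-5-(4-allyloxy-3-methoxyphenyl)-2-(4-benzyloxy-3-methoxyphenyl)-4-methyltetrahydrofuran-3-yl]methyl methanesulfonate
Product: 15 (2S,3S,4S,5R)-5-(4-allyloxy-3-methoxyphenyl)-2-(4-benzyloxy-3-methoxyphenyl)-3,4-dimethyltetrahydrofuran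
Conditions: LiBHEt3, THF, 0 °C → rt
Reagents that add atoms: none
Why: SN2 hydride displacement of the β-branched primary mesylate by the most nucleophilic borohydride; ethers and the four ring stereocentres are untouched.

Step 11
Reactants: 15 (2S,3S,4S,5R)-5-(4-allyloxy-3-methoxyphenyl)-2-(4-benzyloxy-3-methoxyphenyl)-3,4-dimethyltetrahydrofuran
Product: 16 4-[(2R,3S,4S,5S)-5-(4-benzyloxy-3-methoxyphenyl)-3,4-dimethyltetrahydrofuran-2-yl]-2-methoxyphenol (free phenol on ring B)
Conditions: Pd(PPh3)4 (5 mol %), morpholine, THF, rt
Reagents that add atoms: none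
Why: Tsuji–Trost-type deallylation: zerovalent palladium ionises the allyl aryl ether to a π-allyl complex that morpholine captures. The conditions are neutral, so the benzyl ether and the acid-labile C5 centre should survive.

Step 12
Reactants: 17 ethyl (S)-lactate
Product: 18 (S)-2-hydroxy-N-methoxy-N-methylpropanamide
Conditions: MeNHOMe·HCl, i-PrMgCl, THF, −20 → 0 °C
Reagents that add atoms: N,O-dimethylhydroxylamine hydrochloride, CNOC.Cl
Why: Weinreb amide formation by aminolysis of the ester with the chloromagnesium amide; the α-alkoxide formed first should protect the stereocentre from enolisation.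

Step 13
Reactants: 18 (S)-2-hydroxy-N-methoxy-N-methylpropanamide; 19 3,4-dimethoxyphenylmagnesium bromide
Product: 20 (S)-1-(3,4-dimethoxyphenyl)-2-hydroxypropan-1-one
Conditions: i-PrMgCl (1 equiv), THF, −20 °C; then 19, 0 °C → rt; aq NH4Cl
Reagents that add atoms: none
Why: Weinreb ketone synthesis: the magnesium alkoxide and the N-methoxy group hold the tetrahedral adduct as a chelate until work-up, so only one aryl group should add and the stereocentre is not enolised.

Step 14
Reactants: 20 (S)-1-(3,4-dimethoxyphenyl)-2-hydroxypropan-1-one
Product: 21 (S)-1-(3,4-dimethoxyphenyl)-1-oxopropan-2-yl 4-methylbenzenesulfonate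
Conditions: TsCl, Et3N, DMAP (cat.), CH2Cl2, 0 °C
Reagents that add atoms: 4-methylbenzenesulfonyl chloride, Cc1ccc(cc1)S(=O)(=O)Cl
Why: O-sulfonylation with retention, since the C–O bond is not broken; it creates an α-keto sulfonate, a strongly activated SN2 electrophile.

Step 15
Reactants: 16 4-[(2R,3S,4S,5S)-5-(4-benzyloxy-3-methoxyphenyl)-3,4-dimethyltetrahydrofuran-2-yl]-2-methoxyphenol; 21 (S)-1-(3,4-dimethoxyphenyl)-1-oxopropan-2-yl 4-methylbenzenesulfonate
Product: 22 (R)-2-{4-[(2R,3S,4S,5S)-5-(4-benzyloxy-3-methoxyphenyl)-3,4-dimethyltetrahydrofuran-2-yl]-2-methoxyphenoxy}-1-(3,4-dimethoxyphenyl)propan-1-one (C8' R)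
Conditions: BEMP, CH2Cl2, 0 °C → rt
Reagents that add atoms: none
Why: SN2 etherification with inversion at the carbonyl-activated carbon, (S)-sulfonate to (R)-ether. The non-nucleophilic phosphazene base BEMP (2-tert-butylimino-2-diethylamino-1,3-dimethylperhydro-1,3,2-diazaphosphorine) should give a reactive phenoxide at low temperature, mild enough to avoid enolisation at C8' and quinone-methide opening at C5.

Step 16
Reactants: 22 (R)-2-{4-[(2R,3S,4S,5S)-5-(4-benzyloxy-3-methoxyphenyl)-3,4-dimethyltetrahydrofuran-2-yl]-2-methoxyphenoxy}-1-(3,4-dimethoxyphenyl)propan-1-one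
Product: 23 (1R,2R)-2-{4-[(2R,3S,4S,5S)-5-(4-benzyloxy-3-methoxyphenyl)-3,4-dimethyltetrahydrofuran-2-yl]-2-methoxyphenoxy}-1-(3,4-dimethoxyphenyl)propan-1-ol (threo chain on ring B)
Conditions: n-Bu4NBH4, CH2Cl2/MeOH, −40 → −20 °C
Reagents that add atoms: none
Why: Borohydride reduction with a non-coordinating ammonium counter-ion, so no chelate can form. In the polar Felkin–Anh transition state the aryloxy group lies anti to the incoming hydride, which should give the syn (threo) alcohol, C7' R from C8' R.

Step 17
Reactants: 23 (1R,2R)-2-{4-[(2R,3S,4S,5S)-5-(4-benzyloxy-3-methoxyphenyl)-3,4-dimethyltetrahydrofuran-2-yl]-2-methoxyphenoxy}-1-(3,4-dimethoxyphenyl)propan-1-ol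
Product: 24 (1R,2R)-1-(3,4-dimethoxyphenyl)-2-{4-[(2R,3S,4S,5S)-5-(4-hydroxy-3-methoxyphenyl)-3,4-dimethyltetrahydrofuran-2-yl]-2-methoxyphenoxy}propan-1-ol (free phenol on ring A)
Conditions: H2 (1 atm), 10% Pd/C, EtOAc, rt
Reagents that add atoms: none
Why: Hydrogenolysis of the aryl benzyl ether. In neutral solvent at low pressure this primary benzylic C–O bond should cleave well before the secondary benzylic C–O bonds of the ring and the carbinol, which need acid or forcing conditions.

Step 18
Reactants: 25 methyl (R)-lactate
Product: 26 (R)-2-hydroxy-N-methoxy-N-methylpropanamide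
Conditions: MeNHOMe·HCl, i-PrMgCl, THF, −20 → 0 °C
Reagents that add atoms: N,O-dimethylhydroxylamine hydrochloride, CNOC.Cl
Why: Weinreb amide formation as in step 12, in the enantiomeric series.

Step 19
Reactants: 26 (R)-2-hydroxy-N-methoxy-N-methylpropanamide; 19 3,4-dimethoxyphenylmagnesium bromide
Product: 27 (R)-1-(3,4-dimethoxyphenyl)-2-hydroxypropan-1-one
Conditions: i-PrMgCl (1 equiv), THF, −20 °C; then 19, 0 °C → rt; aq NH4Cl
Reagents that add atoms: none
Why: Weinreb ketone synthesis as in step 13; the chelated adduct should prevent over-addition and enolisation.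

Step 20
Reactants: 27 (R)-1-(3,4-dimethoxyphenyl)-2-hydroxypropan-1-one
Product: 28 (R)-1-(3,4-dimethoxyphenyl)-1-oxopropan-2-yl 4-methylbenzenesulfonate
Conditions: TsCl, Et3N, DMAP (cat.), CH2Cl2, 0 °C
Reagents that add atoms: 4-methylbenzenesulfonyl chloride, Cc1ccc(cc1)S(=O)(=O)Cl
Why: O-sulfonylation with retention as in step 14.

Step 21
Reactants: 24 (1R,2R)-1-(3,4-dimethoxyphenyl)-2-{4-[(2R,3S,4S,5S)-5-(4-hydroxy-3-methoxyphenyl)-3,4-dimethyltetrahydrofuran-2-yl]-2-methoxyphenoxy}propan-1-ol; 28 (R)-1-(3,4-dimethoxyphenyl)-1-oxopropan-2-yl 4-methylbenzenesulfonate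
Product: 29 (S)-1-(3,4-dimethoxyphenyl)-2-{4-[(2S,3S,4S,5R)-5-{4-[(1R,2R)-1-(3,4-dimethoxyphenyl)-1-hydroxypropan-2-yloxy]-3-methoxyphenyl}-3,4-dimethyltetrahydrofuran-2-yl]-2-methoxyphenoxy}propan-1-one (C8 S)
Conditions: BEMP, CH2Cl2, 0 °C → rt
Reagents that add atoms: none
Why: SN2 etherification with inversion as in step 15, (R)-sulfonate to (S)-ether; the phenol is deprotonated and alkylated in preference to the far less acidic secondary alcohol of the ring B chain.

Step 22
Reactants: 29 (S)-1-(3,4-dimethoxyphenyl)-2-{4-[(2S,3S,4S,5R)-5-{4-[(1R,2R)-1-(3,4-dimethoxyphenyl)-1-hydroxypropan-2-yloxy]-3-methoxyphenyl}-3,4-dimethyltetrahydrofuran-2-yl]-2-methoxyphenoxy}propan-1-one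
Product: 30 (1R,2S)-1-(3,4-dimethoxyphenyl)-2-{4-[(2S,3S,4S,5R)-5-{4-[(1R,2R)-1-(3,4-dimethoxyphenyl)-1-hydroxypropan-2-yloxy]-3-methoxyphenyl}-3,4-dimethyltetrahydrofuran-2-yl]-2-methoxyphenoxy}propan-1-ol (target)
Conditions: Zn(BH4)2, Et2O/THF, −20 → 0 °C
Reagents that add atoms: none
Why: Chelation-controlled reduction: zinc should bridge the carbonyl oxygen and the α-aryloxy oxygen, helped by the neighbouring methoxy group, and hydride then enters on the face away from the C8 methyl. This should give the anti (erythro) alcohol, C7 R from C8 S; the free C7' alcohol only consumes hydride.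

## Compound list

1 | coniferaldehyde, (E)-3-(4-hydroxy-3-methoxyphenyl)prop-2-enal | COc1cc(/C=C/C=O)ccc1O | starting material
2 | allyl bromide | C=CCBr | starting material
3 | (E)-3-(4-allyloxy-3-methoxyphenyl)prop-2-enal | C=CCOc1ccc(/C=C/C=O)cc1OC | intermediate
4 | dimethyl bromomalonate | COC(=O)C(Br)C(=O)OC | starting material
5 | dimethyl (2S,3R)-2-(4-allyloxy-3-methoxyphenyl)-3-formylcyclopropane-1,1-dicarboxylate | C=CCOc1ccc(cc1OC)[C@@H]1[C@@H](C=O)C1(C(=O)OC)C(=O)OC | intermediate
6 | dimethyl (2S,3R)-2-(4-allyloxy-3-methoxyphenyl)-3-(hydroxymethyl)cyclopropane-1,1-dicarboxylate | C=CCOc1ccc(cc1OC)[C@@H]1[C@@H](CO)C1(C(=O)OC)C(=O)OC | intermediate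
7 | dimethyl (2S,3R)-2-(4-allyloxy-3-methoxyphenyl)-3-(iodomethyl)cyclopropane-1,1-dicarboxylate | C=CCOc1ccc(cc1OC)[C@@H]1[C@@H](CI)C1(C(=O)OC)C(=O)OC | intermediate
8 | dimethyl (2S,3R)-2-(4-allyloxy-3-methoxyphenyl)-3-methylcyclopropane-1,1-dicarboxylate | C=CCOc1ccc(cc1OC)[C@@H]1[C@@H](C)C1(C(=O)OC)C(=O)OC | intermediate
9 | 4-benzyloxy-3-methoxybenzaldehyde | COc1cc(C=O)ccc1OCc1ccccc1 | starting material
10 | dimethyl (2R,4S,5R)-5-(4-allyloxy-3-methoxyphenyl)-2-(4-benzyloxy-3-methoxyphenyl)-4-methyltetrahydrofuran-3,3-dicarboxylate | c1ccccc1COc2ccc([C@H]3O[C@@H](c4ccc(OCC=C)c(OC)c4)[C@@H](C)C3(C(=O)OC)C(=O)OC)cc2OC | intermediate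
11 | methyl (2S,4S,5R)-5-(4-allyloxy-3-methoxyphenyl)-2-(4-benzyloxy-3-methoxyphenyl)-4-methyltetrahydrofuran-3-carboxylate, mixture of C3 epimers | c1ccccc1COc2ccc([C@H]3O[C@@H](c4ccc(OCC=C)c(OC)c4)[C@@H](C)C3C(=O)OC)cc2OC | intermediate
12 | methyl (2S,3S,4S,5R)-5-(4-allyloxy-3-methoxyphenyl)-2-(4-benzyloxy-3-methoxyphenyl)-4-methyltetrahydrofuran-3-carboxylate | c1ccccc1COc2ccc([C@H]3O[C@@H](c4ccc(OCC=C)c(OC)c4)[C@@H](C)[C@@H]3C(=O)OC)cc2OC | intermediate
13 | [(2S,3R,4S,5R)-5-(4-allyloxy-3-methoxyphenyl)-2-(4-benzyloxy-3-methoxyphenyl)-4-methyltetrahydrofuran-3-yl]methanol | c1ccccc1COc2ccc([C@H]3O[C@@H](c4ccc(OCC=C)c(OC)c4)[C@@H](C)[C@@H]3CO)cc2OC | intermediate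
14 | [(2S,3R,4S,5R)-5-(4-allyloxy-3-methoxyphenyl)-2-(4-benzyloxy-3-methoxyphenyl)-4-methyltetrahydrofuran-3-yl]methyl methanesulfonate | c1ccccc1COc2ccc([C@H]3O[C@@H](c4ccc(OCC=C)c(OC)c4)[C@@H](C)[C@@H]3COS(C)(=O)=O)cc2OC | intermediate
15 | (2S,3S,4S,5R)-5-(4-allyloxy-3-methoxyphenyl)-2-(4-benzyloxy-3-methoxyphenyl)-3,4-dimethyltetrahydrofuran | c1ccccc1COc2ccc([C@H]3O[C@@H](c4ccc(OCC=C)c(OC)c4)[C@@H](C)[C@@H]3C)cc2OC | intermediate
16 | 4-[(2R,3S,4S,5S)-5-(4-benzyloxy-3-methoxyphenyl)-3,4-dimethyltetrahydrofuran-2-yl]-2-methoxyphenol | c1ccccc1COc2ccc([C@H]3O[C@@H](c4ccc(O)c(OC)c4)[C@@H](C)[C@@H]3C)cc2OC | intermediate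
17 | ethyl (S)-lactate | CCOC(=O)[C@H](C)O | starting material
18 | (S)-2-hydroxy-N-methoxy-N-methylpropanamide | C[C@H](O)C(=O)N(C)OC | intermediate
19 | 3,4-dimethoxyphenylmagnesium bromide | COc1ccc([Mg]Br)cc1OC | starting material
20 | (S)-1-(3,4-dimethoxyphenyl)-2-hydroxypropan-1-one | C[C@H](O)C(=O)c1ccc(OC)c(OC)c1 | intermediate
21 | (S)-1-(3,4-dimethoxyphenyl)-1-oxopropan-2-yl 4-methylbenzenesulfonate | C[C@H](OS(=O)(=O)c1ccc(C)cc1)C(=O)c1ccc(OC)c(OC)c1 | intermediate
22 | (R)-2-{4-[(2R,3S,4S,5S)-5-(4-benzyloxy-3-methoxyphenyl)-3,4-dimethyltetrahydrofuran-2-yl]-2-methoxyphenoxy}-1-(3,4-dimethoxyphenyl)propan-1-one | c1ccccc1COc2ccc([C@H]3O[C@@H](c4ccc(O[C@H](C)C(=O)c5ccc(OC)c(OC)c5)c(OC)c4)[C@@H](C)[C@@H]3C)cc2OC | intermediate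
23 | (1R,2R)-2-{4-[(2R,3S,4S,5S)-5-(4-benzyloxy-3-methoxyphenyl)-3,4-dimethyltetrahydrofuran-2-yl]-2-methoxyphenoxy}-1-(3,4-dimethoxyphenyl)propan-1-ol | c1ccccc1COc2ccc([C@H]3O[C@@H](c4ccc(O[C@H](C)[C@H](O)c5ccc(OC)c(OC)c5)c(OC)c4)[C@@H](C)[C@@H]3C)cc2OC | intermediate
24 | (1R,2R)-1-(3,4-dimethoxyphenyl)-2-{4-[(2R,3S,4S,5S)-5-(4-hydroxy-3-methoxyphenyl)-3,4-dimethyltetrahydrofuran-2-yl]-2-methoxyphenoxy}propan-1-ol | Oc1ccc([C@H]2O[C@@H](c3ccc(O[C@H](C)[C@H](O)c4ccc(OC)c(OC)c4)c(OC)c3)[C@@H](C)[C@@H]2C)cc1OC | intermediate
25 | methyl (R)-lactate | COC(=O)[C@@H](C)O | starting material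
26 | (R)-2-hydroxy-N-methoxy-N-methylpropanamide | C[C@@H](O)C(=O)N(C)OC | intermediate
27 | (R)-1-(3,4-dimethoxyphenyl)-2-hydroxypropan-1-one | C[C@@H](O)C(=O)c1ccc(OC)c(OC)c1 | intermediate
28 | (R)-1-(3,4-dimethoxyphenyl)-1-oxopropan-2-yl 4-methylbenzenesulfonate | C[C@@H](OS(=O)(=O)c1ccc(C)cc1)C(=O)c1ccc(OC)c(OC)c1 | intermediate
29 | (S)-1-(3,4-dimethoxyphenyl)-2-{4-[(2S,3S,4S,5R)-5-{4-[(1R,2R)-1-(3,4-dimethoxyphenyl)-1-hydroxypropan-2-yloxy]-3-methoxyphenyl}-3,4-dimethyltetrahydrofuran-2-yl]-2-methoxyphenoxy}propan-1-one | COc1ccc(C(=O)[C@H](C)Oc2ccc([C@H]3O[C@@H](c4ccc(O[C@H](C)[C@H](O)c5ccc(OC)c(OC)c5)c(OC)c4)[C@@H](C)[C@@H]3C)cc2OC)cc1OC | intermediate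
30 | (1R,2S)-1-(3,4-dimethoxyphenyl)-2-{4-[(2S,3S,4S,5R)-5-{4-[(1R,2R)-1-(3,4-dimethoxyphenyl)-1-hydroxypropan-2-yloxy]-3-methoxyphenyl}-3,4-dimethyltetrahydrofuran-2-yl]-2-methoxyphenoxy}propan-1-ol | COc1ccc([C@@H](O)[C@H](C)Oc2ccc([C@H]3O[C@@H](c4ccc(O[C@H](C)[C@H](O)c5ccc(OC)c(OC)c5)c(OC)c4)[C@@H](C)[C@@H]3C)cc2OC)cc1OC | target

## Step count and least certain steps

Total step count: 22. Longest linear sequence: 16 steps (steps 1 to 11, 15 to 17, 21 and 22). The two sulfonates are made in side branches of three steps each (steps 12 to 14 and 18 to 20).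

**Step 6 (key step).** The most likely failure is full ionisation of the benzylic bond before the aldehyde captures it, because the 4-alkoxy-3-methoxyphenyl group stabilises a cation strongly. That would cost the inversion fidelity at C5, allow proton loss from C4 to an open-chain styrylmalonate, and let the product reopen and drift to the 2,5-trans isomer. A change of promoter (for example AlCl3) would be tried first but is only a change of conditions. The fallback weakens the donor instead. It sets out from 1, which is acylated with pivaloyl chloride to (E)-3-(3-methoxy-4-pivaloyloxyphenyl)prop-2-enal F1. The operations of steps 2 to 5 then lead through the formylcyclopropane dimethyl (2S,3R)-3-formyl-2-(3-methoxy-4-pivaloyloxyphenyl)cyclopropane-1,1-dicarboxylate F2, the carbinol dimethyl (2S,3R)-3-(hydroxymethyl)-2-(3-methoxy-4-pivaloyloxyphenyl)cyclopropane-1,1-dicarboxylate F3 and the iodide dimethyl (2S,3R)-3-(iodomethyl)-2-(3-methoxy-4-pivaloyloxyphenyl)cyclopropane-1,1-dicarboxylate F4 to dimethyl (2S,3R)-2-(3-methoxy-4-pivaloyloxyphenyl)-3-methylcyclopropane-1,1-dicarboxylate F5, whose aryl group is a donor of about the strength of phenyl. Annulation of F5 with 9 under the same tin catalysis at 0 °C to room temperature should then run in the SN2-like manifold to dimethyl (2R,4S,5R)-2-(4-benzyloxy-3-methoxyphenyl)-5-(3-methoxy-4-pivaloyloxyphenyl)-4-methyltetrahydrofuran-3,3-dicarboxylate F6. Methanolysis (K2CO3, MeOH, rt) would give the phenol dimethyl (2R,4S,5R)-2-(4-benzyloxy-3-methoxyphenyl)-5-(4-hydroxy-3-methoxyphenyl)-4-methyltetrahydrofuran-3,3-dicarboxylate F7, and allylation with 2 (K2CO3, DMF) comes back to the route at 10.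

**Step 5.** The most likely failure is ring opening during the displacement, either by electron transfer from borohydride to the iodide (a cyclopropylcarbinyl radical opens at once) or by ionisation assisted by the aryl-bearing ring bond; ester-oxygen participation to a lactone is a further drain. The fallback brings the methyl group in with the alkene and makes the ring by carbene transfer. It sets out from 2, which O-allylates purchased (E)-isoeugenol (K2CO3, DMF) to 1-allyloxy-2-methoxy-4-[(E)-prop-1-enyl]benzene F8. Dimethyl malonate, activated in the flask as its phenyliodonium ylide with PhI(OAc)2, would then be transferred to the electron-rich propenyl double bond by a monovalent copper catalyst (Cu(MeCN)4PF6) with a chiral bisoxazoline ligand of the sense that gives (2S,3R). This enantioselective, stereospecific syn addition keeps aryl and methyl trans and comes back to the route at 8.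

**Step 7.** The most likely failure is aromatic Claisen rearrangement of the allyl aryl ether at the temperature of the dealkoxycarbonylation, together with incomplete equilibration at C3. The fallback lowers the thermal demand by separating hydrolysis from decarboxylation. It sets out from 10, which is mono-saponified (KOH, 1 equiv, MeOH/H2O, 40 °C) to the half-ester (2R,4S,5R)-5-(4-allyloxy-3-methoxyphenyl)-2-(4-benzyloxy-3-methoxyphenyl)-3-methoxycarbonyl-4-methyltetrahydrofuran-3-carboxylic acid F9. Decarboxylation of this malonic half-acid in pyridine at 100 °C gives 11, and the methoxide equilibration of step 7 comes back to the route at 12.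

**Step 15 (and likewise step 21).** The most likely failure is base-induced enolisation of the α-sulfonyloxy ketone or of the α-aryloxy ketone product, which would erode the configuration at C8', or elimination of sulfonate to an enone. The fallback replaces the base-mediated displacement by a redox condensation: 16 and the hydroxy ketone 20 are coupled under Mitsunobu conditions (PPh3, diisopropyl azodicarboxylate, THF, 0 °C), which also inverts the carbinol carbon. It sets out from 16 and 20, comes back to the route at 22 and makes no new compound (entry F0).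

**Step 22.** The most likely failure is poor facial selectivity, because an aryloxy oxygen is a weak donor and a non-chelated transition state would lead to the C7 S (threo) epimer. The fallback changes from substrate control to reagent control: Corey–Bakshi–Shibata reduction of 29 with the (R)-2-methyl oxazaborolidine catalyst and BH3·SMe2 in THF at −20 °C. By the usual model, with the veratryl group as the larger substituent, this should deliver hydride to the face that gives C7 R. It sets out from 29, comes back to the route at 30 and makes no new compound (entry F0).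

## Further compounds

F1 | step 6 | (E)-3-(3-methoxy-4-pivaloyloxyphenyl)prop-2-enal | CC(C)(C)C(=O)Oc1ccc(/C=C/C=O)cc1OC
F2 | step 6 | dimethyl (2S,3R)-3-formyl-2-(3-methoxy-4-pivaloyloxyphenyl)cyclopropane-1,1-dicarboxylate | CC(C)(C)C(=O)Oc1ccc(cc1OC)[C@@H]1[C@@H](C=O)C1(C(=O)OC)C(=O)OC
F3 | step 6 | dimethyl (2S,3R)-3-(hydroxymethyl)-2-(3-methoxy-4-pivaloyloxyphenyl)cyclopropane-1,1-dicarboxylate | CC(C)(C)C(=O)Oc1ccc(cc1OC)[C@@H]1[C@@H](CO)C1(C(=O)OC)C(=O)OC
F4 | step 6 | dimethyl (2S,3R)-3-(iodomethyl)-2-(3-methoxy-4-pivaloyloxyphenyl)cyclopropane-1,1-dicarboxylate | CC(C)(C)C(=O)Oc1ccc(cc1OC)[C@@H]1[C@@H](CI)C1(C(=O)OC)C(=O)OC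
F5 | step 6 | dimethyl (2S,3R)-2-(3-methoxy-4-pivaloyloxyphenyl)-3-methylcyclopropane-1,1-dicarboxylate | CC(C)(C)C(=O)Oc1ccc(cc1OC)[C@@H]1[C@@H](C)C1(C(=O)OC)C(=O)OC
F6 | step 6 | dimethyl (2R,4S,5R)-2-(4-benzyloxy-3-methoxyphenyl)-5-(3-methoxy-4-pivaloyloxyphenyl)-4-methyltetrahydrofuran-3,3-dicarboxylate | c1ccccc1COc2ccc([C@H]3O[C@@H](c4ccc(OC(=O)C(C)(C)C)c(OC)c4)[C@@H](C)C3(C(=O)OC)C(=O)OC)cc2OC
F7 | step 6 | dimethyl (2R,4S,5R)-2-(4-benzyloxy-3-methoxyphenyl)-5-(4-hydroxy-3-methoxyphenyl)-4-methyltetrahydrofuran-3,3-dicarboxylate | c1ccccc1COc2ccc([C@H]3O[C@@H](c4ccc(O)c(OC)c4)[C@@H](C)C3(C(=O)OC)C(=O)OC)cc2OC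
F8 | step 5 | 1-allyloxy-2-methoxy-4-[(E)-prop-1-enyl]benzene | C=CCOc1ccc(/C=C/C)cc1OC
F9 | step 7 | (2R,4S,5R)-5-(4-allyloxy-3-methoxyphenyl)-2-(4-benzyloxy-3-methoxyphenyl)-3-methoxycarbonyl-4-methyltetrahydrofuran-3-carboxylic acid (C3 not defined) | c1ccccc1COc2ccc([C@H]3O[C@@H](c4ccc(OCC=C)c(OC)c4)[C@@H](C)C3(C(=O)O)C(=O)OC)cc2OC
F0 | step 15 | none | none
F0 | step 22 | none | none
A1 | alternative 1 | bis(4-O-demethyl) analogue of 30, both carbinols R | Oc1ccc([C@@H](O)[C@H](C)Oc2ccc([C@H]3O[C@@H](c4ccc(O[C@H](C)[C@H](O)c5ccc(O)c(OC)c5)c(OC)c4)[C@@H](C)[C@@H]3C)cc2OC)cc1OC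
A2 | alternative 1 | (2S,3S,4S,5R)-2-{4-[(S)-1-(4-hydroxy-3-methoxyphenyl)propan-2-yloxy]-3-methoxyphenyl}-5-{4-[(R)-1-(4-hydroxy-3-methoxyphenyl)propan-2-yloxy]-3-methoxyphenyl}-3,4-dimethyltetrahydrofuran | Oc1ccc(C[C@H](C)Oc2ccc([C@H]3O[C@@H](c4ccc(O[C@H](C)Cc5ccc(O)c(OC)c5)c(OC)c4)[C@@H](C)[C@@H]3C)cc2OC)cc1OC
A3 | alternative 2 | (2S,3S,4S,5R)-2-(4-hydroxy-3-methoxyphenyl)-5-(4-tert-butyldimethylsilyloxy-3-methoxyphenyl)-3,4-dimethyltetrahydrofuran | Oc1ccc([C@H]2O[C@@H](c3ccc(O[Si](C)(C)C(C)(C)C)c(OC)c3)[C@@H](C)[C@@H]2C)cc1OC
A4 | alternative 2 | (1R,2S,3R)-1-(4-tert-butyldimethylsilyloxy-3-methoxyphenyl)-4-(4-hydroxy-3-methoxyphenyl)-2,3-dimethylbutan-1-ol | Oc1ccc(C[C@@H](C)[C@H](C)[C@@H](O)c2ccc(O[Si](C)(C)C(C)(C)C)c(OC)c2)cc1OC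
A5 | alternative 3 | (3S,4S,5S)-5-(4-benzyloxy-3-methoxyphenyl)-3,4-dimethyldihydrofuran-2(3H)-one (all-trans) | c1ccccc1COc2ccc([C@H]3OC(=O)[C@@H](C)[C@@H]3C)cc2OC
A6 | alternative 3 | (S)-5-(4-benzyloxy-3-methoxyphenyl)furan-2(5H)-one | c1ccccc1COc2ccc([C@H]3OC(=O)C=C3)cc2OC
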